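**Conventions and assumptions.** Guaianolide numbering is used for each C15 half. Unprimed atoms belong to the half that keeps the C4=C5 double bond, primed atoms to the oxa-bridged half. The building blocks that supply the carbon skeleton (1, 3, 8, 13) are numbered as reactants, and other atom-donating reagents stand on the reagent line. The C3 carbinol drawn in 15–18 is a temporary centre; the epimer shown is the one expected, and either epimer would serve because step 13 removes it.

## Analysis of the target

Anabsin (29) is a C30 dimer of two identical 6,12-guaianolide units. Each unit has a five-membered carbocycle, a seven-membered carbocycle and a trans-fused γ-lactone, and with the two rings created by the union the molecule has eight rings. The halves are joined by C2–C2′ and C3–C5′, which together with C1′ and C3′–C4′ form a norbornane, and an ether oxygen links C10′ to C4′ in an oxolane. Of the sixteen stereocentres, C1, C6, C7, C10 and C11 have the same configuration in both halves (1R,6S,7S,10S,11S; 1α-H, 6β-H, 7α-H, 10β-oxygen, 11α-methyl). C2, C2′, C3, C3′, C4′ and C5′ all lie on the norbornane core and depend on how the halves are joined. Sensitive points are the epimerisable C11 centres of the lactones, the tertiary C10 carbinol (open to elimination and, in open-chain precursors, to retro-aldol cleavage), and the allylic positions next to the C4=C5 alkene. The difficulty is the unsymmetrical union of two identical halves around a congested core, together with two seven-membered rings that each carry a tertiary carbinol next to the ring fusion. The strategy rests on the C8–C9 and C8′–C9′ bonds: in both seven-membered rings they are unsubstituted two-carbon links between lactone carbon C7 and carbinol carbon C10. Both rings can therefore be closed at once from vinyl groups on C7 and C10 of a twofold-symmetric open precursor, without creating any stereocentre.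

## Retrosynthetic reasoning

**29 to 28.** The C3–C5′ bond and the C4′–O bond of the ether bridge are cut together. These are the two bonds that make the halves different, and removing them gives the C2-symmetric bis(allylic alcohol) 28. In the forward direction ionisation of either C3 hydroxyl gives the same allyl cation. The C4′=C5′ alkene of the other half is held over C3 by the C2–C2′ bond and attacks through C5′, and the C10′ hydroxyl captures the C4′ cation. The tether fixes the face of every new bond.

**28 to 25.** The two C3 carbinols are traced to the ketones of bis-enone 25. Hydride is expected to enter anti to the neighbouring half and give the 3α-alcohols (26), so an inversion through the esters 27 is planned. The target needs the C3′ oxygen on the β-face.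

**25 to 23.** After a C8=C9 double bond is introduced in each half (24), the two seven-membered rings are opened across C8–C9 and C8′–C9′ to give tetraene 23. The cut is placed there because these carbons carry no substituent and no stereocentre, so ring closure by olefin metathesis needs only chemoselectivity. Opening C1–C10, C5–C6 or C6–C7 instead would make the ring closure responsible for stereocentres. All twelve stereocentres of 23 are set earlier on small monocyclic intermediates.

**23 to 21.** The C2–C2′ bond is cut to two molecules of one enone, 21 (22 is the silyl-protected dimer). The forward reaction is oxidative coupling of the α′-enolate. Each new centre forms anti to the C1 side chain, and because both partners are the same enantiomer no meso isomer is possible.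

**21 to 19.** The C10 vinyl group is traced to a terminal 1,2-diol (20) masked as a dioxolane (19). This is done for two reasons. A free C10 vinyl group would close a six-membered carbocycle with the C6 vinyl group during the earlier butenolide-forming metathesis. The dioxolane stereocentre is also the element that controls C10 and C1 when the side chain is attached, which an acceptor carrying the vinyl group directly could not do (methyl and vinyl are too similar in size).

**19 to 14.** The lactone is taken apart in the order C11–CH3 (enolate methylation anti to the vinyl group, 17 to 18), C7–vinyl (conjugate addition of 8 anti to the C6 substituent, 16 to 17) and C7=C11 (metathesis of the acrylate made from 13). The methyl group is added by alkylation because protonation of an α-methyl enolate would place it cis to the vinyl group. The ring ketone is held as the alcohol through 15–18. In the enone form the C6 hydrogen of the butenolide would be doubly vinylogous and easily lost, and the ketone α′-methylene would compete in the lactone methylation.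

**14 to 10.** The C6–C7 bond is cut to aldehyde 11 and a vinyl nucleophile from 8 under catalyst control, since C6 is too far from C1 for substrate control. The aldehyde comes from the terminal alkene of dienone 10.

**10 to 1, 3 and 8.** The C5–C6 bond is cut by a Stork–Danheiser transform to vinylogous ester 7 and 8. The C1–C10 bond is cut by an aldol transform to the enolate of 2 and the chiral-pool ketone 5 (from ester 3); 2 comes from dione 1. This aldol is the only step that has to create absolute configuration in the ring portion.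

## Alternatives that were turned down

**Alternative 1: late double oxymercuration.** Both tertiary C–O bonds (C10–OH in the unprimed half and C10′–O of the ether bridge) would be made last from exocyclic methylene groups at C10 and C10′. Hg(OAc)2 in aqueous THF would add water at C10 and let the C4′ hydroxyl add to C10′, closing the oxolane; NaBH4 would then remove mercury and give the silyl ether A1, one deprotection from 29. In its favour, two C–O bonds and a ring form in one flask at the end, and the Markovnikov regiochemistry is dependable. It is stronger than the chosen route in one respect: no tertiary allylic carbinol has to be protected and carried through enolate and metathesis chemistry. Against it, the C10 configuration would depend on which face of a mercurinium ion on a flexible cycloheptane is opened by external water, and nothing in the substrate secures the 10β-hydroxyl. The C4=C5 alkene could also compete for mercury. The approach also presupposes the norbornane bond C3–C5′ and the C4′ tertiary alcohol, so the hardest C–C bond and the C4′ oxygenation would each need a separate solution. The chosen route makes C3–C5′ and C4′–O in one cationic step and fixes C10 early from a chiral-pool ketone, at the price of a protecting group.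

**Alternative 2: double chromium allylation.** The C6–C7 and C6′–C7′ bonds would be formed, with the lactone C–O bonds following. CrCl2 would convert an allylic bromide of the 2-(bromomethyl)enoate type at the end of each C10 side chain into an allylchromium. This would add through C7 to an aldehyde carbon C6 on C5, closing both seven-membered rings; lactonisation would give the bis(α-methylene lactone) A2. It builds four rings and four stereocentres (C6, C7 and their primed counterparts) in one operation, against two rings and no stereocentre in the chosen key step, so it is clearly stronger in bond economy, and chromium allyls tolerate ketones and esters. Against it, the trans relationship C6/C7 and the relationship of C6 to C1 would have to come out right in both halves at once from a cyclic transition state inside a forming seven-membered ring. A2 would still need both exocyclic methylenes reduced to 11α-methyl groups without touching the enones, plus desilylation. Its precursor would combine 4-oxo-enals with allylic bromides that must survive or follow the C2–C2′ coupling. The chosen route needs about as many steps but places no stereocentre at risk in the ring closure, because C6, C7 and C11 are set beforehand on a simple monocyclic lactone.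

**Alternative 3: cathodic enone–ketone cyclisation.** Only C3–C5′ would be formed, by reductive umpolung. One-electron reduction of one enone of bis-enone 25 would give a radical anion whose β-carbon C5′ adds to the C3 carbonyl, giving the norbornane hydroxy ketone A3. It starts from the same symmetric compound 25 as the chosen endgame and needs no carbinol inversion, and on that point it is stronger. Against it, A3 has the wrong functionality at three positions. C3 carries a tertiary hydroxyl that would have to be removed without moving C4=C5. C4′ is a methine that would still have to be oxygenated and bridged to C10′. C3′ is a ketone that would have to be reduced from the correct face. β,β-Coupling and simple saturation of the enone would also compete at the electrode. The cationic endgame of the chosen route forms the same bond, leaves C3 as CH, makes the C4′–O bond in the same step and keeps C3′ at the alcohol level; the cost is a two-step inversion.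

Key step: step 18

## Route

Step 1
Reactants: 1 2-methylcyclopentane-1,3-dione
Product: 2 2-methyl-3-(2-methylpropoxy)cyclopent-2-en-1-one
Conditions: iBuOH, TsOH·H2O (cat.), toluene, reflux, Dean–Stark
Reagents that add atoms: 2-methylpropan-1-ol, CC(C)CO
Why: Acid-catalysed enol etherification of a symmetrical cyclic 1,3-dione with azeotropic removal of water; because 1 is symmetrical only one vinylogous ester can form.

Step 2
Reactants: 3 methyl (4S)-2,2-dimethyl-1,3-dioxolane-4-carboxylate
Product: 5 1-[(4S)-2,2-dimethyl-1,3-dioxolan-4-yl]ethan-1-one, via Weinreb amide 4 (not isolated)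
Conditions: MeNH(OMe)·HCl, iPrMgCl, THF, −20 °C; then MeMgBr, −20 → 0 °C; aq. NH4Cl
Reagents that add atoms: methylmagnesium bromide, C[Mg]Br; N,O-dimethylhydroxylamine hydrochloride, CNOC.Cl (its atoms stay in 4 only)
Why: Weinreb ketone synthesis: the magnesium amide converts the ester into amide 4, whose chelated tetrahedral adduct with the Grignard reagent releases the methyl ketone only on work-up, so over-addition and epimerisation of the α-alkoxy centre should be avoided.

Step 3
Reactants: 2 2-methyl-3-(2-methylpropoxy)cyclopent-2-en-1-one; 5 1-[(4S)-2,2-dimethyl-1,3-dioxolan-4-yl]ethan-1-one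
Product: 6 (5S)-5-[(1R)-1-[(4S)-2,2-dimethyl-1,3-dioxolan-4-yl]-1-hydroxyethyl]-2-methyl-3-(2-methylpropoxy)cyclopent-2-en-1-one
Conditions: LiN(iPr)2, THF, −78 °C; then 5, −78 °C; AcOH quench at −78 °C
Reagents that add atoms: none
Why: Kinetic α′-deprotonation of the vinylogous ester gives the cross-conjugated lithium enolate, which adds to the activated α-alkoxy ketone (aldol addition to a ketone). Felkin–Anh attack anti to the dioxolane C–O bond of the (S)-ketone should set C10, and a Zimmerman–Traxler chair with the branched dioxolanyl group equatorial and the ring enolate of fixed (E)-geometry should place the ring CH2 anti to the new hydroxyl, which sets C1.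

Step 4
Reactants: 6 (5S)-5-[(1R)-1-[(4S)-2,2-dimethyl-1,3-dioxolan-4-yl]-1-hydroxyethyl]-2-methyl-3-(2-methylpropoxy)cyclopent-2-en-1-one
Product: 7 (5S)-5-[(1R)-1-(tert-butyldimethylsilyloxy)-1-[(4S)-2,2-dimethyl-1,3-dioxolan-4-yl]ethyl]-2-methyl-3-(2-methylpropoxy)cyclopent-2-en-1-one
Conditions: TBSOTf, 2,6-lutidine, CH2Cl2, −78 → 0 °C
Reagents that add atoms: tert-butyldimethylsilyl trifluoromethanesulfonate, CC(C)(C)[Si](C)(C)OS(=O)(=O)C(F)(F)F
Why: Silyl triflate silylation of a hindered tertiary alcohol; the ether blocks retro-aldol cleavage of the β-hydroxy ketone in the next organometallic step and is stable to the later acidic steps.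

Step 5
Reactants: 7 (5S)-5-[(1R)-1-(tert-butyldimethylsilyloxy)-1-[(4S)-2,2-dimethyl-1,3-dioxolan-4-yl]ethyl]-2-methyl-3-(2-methylpropoxy)cyclopent-2-en-1-one; 8 vinylmagnesium bromide
Product: 10 (4R)-4-[(1R)-1-(tert-butyldimethylsilyloxy)-1-[(4S)-2,2-dimethyl-1,3-dioxolan-4-yl]ethyl]-3-ethenyl-2-methylcyclopent-2-en-1-one, via tertiary vinyl carbinol 9 (not isolated)
Conditions: 8, CeCl3, THF, −78 → 0 °C; then 1 M HCl, 0 °C, 15 min
Reagents that add atoms: water, O
Why: Stork–Danheiser transposition: the organocerium reagent from 8 adds 1,2 to the hindered, enolisable vinylogous-ester carbonyl, and dilute acid ionises the bis-allylic alcohol 9 and hydrolyses the enol ether, which moves the carbonyl to C3 and leaves the vinyl group on C5. C1 and C10 are not touched.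

Step 6
Reactants: 10 (4R)-4-[(1R)-1-(tert-butyldimethylsilyloxy)-1-[(4S)-2,2-dimethyl-1,3-dioxolan-4-yl]ethyl]-3-ethenyl-2-methylcyclopent-2-en-1-one
Product: 11 (5R)-5-[(1R)-1-(tert-butyldimethylsilyloxy)-1-[(4S)-2,2-dimethyl-1,3-dioxolan-4-yl]ethyl]-2-methyl-3-oxocyclopent-1-ene-1-carbaldehyde
Conditions: OsO4 (cat.), NaIO4, 2,6-lutidine, dioxane/H2O, rt
Reagents that add atoms: sodium periodate, [Na+].[O-]I(=O)(=O)=O (oxygen delivered through osmium tetroxide, O=[Os](=O)(=O)=O)
Why: Lemieux–Johnson cleavage: OsO4 dihydroxylates the monosubstituted terminal alkene much faster than the tetrasubstituted, electron-poor ring alkene, and periodate cleaves the diol to the C6 aldehyde.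

Step 7
Reactants: 11 (5R)-5-[(1R)-1-(tert-butyldimethylsilyloxy)-1-[(4S)-2,2-dimethyl-1,3-dioxolan-4-yl]ethyl]-2-methyl-3-oxocyclopent-1-ene-1-carbaldehyde; 8 vinylmagnesium bromide
Product: 12 (4R)-4-[(1R)-1-(tert-butyldimethylsilyloxy)-1-[(4S)-2,2-dimethyl-1,3-dioxolan-4-yl]ethyl]-3-[(1S)-1-hydroxyprop-2-en-1-yl]-2-methylcyclopent-2-en-1-one
Conditions: Zn(CH=CH2)2 (from 8 and ZnCl2, Mg salts removed with dioxane), (−)-3-exo-(dimethylamino)isoborneol (10 mol%), toluene, −20 → 0 °C; aq. NH4Cl
Reagents that add atoms: none
Why: Amino-alcohol-catalysed enantioselective addition of a diorganozinc to an aldehyde; the ketone is inert to the zinc reagent. By analogy with dialkylzinc additions, this ligand should direct the vinyl group to the Si face and give the (6S)-carbinol under reagent control, the existing centres being remote.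

Step 8
Reactants: 12 (4R)-4-[(1R)-1-(tert-butyldimethylsilyloxy)-1-[(4S)-2,2-dimethyl-1,3-dioxolan-4-yl]ethyl]-3-[(1S)-1-hydroxyprop-2-en-1-yl]-2-methylcyclopent-2-en-1-one; 13 acryloyl chloride
Product: 14 (1S)-1-[(5R)-5-[(1R)-1-(tert-butyldimethylsilyloxy)-1-[(4S)-2,2-dimethyl-1,3-dioxolan-4-yl]ethyl]-2-methyl-3-oxocyclopent-1-en-1-yl]prop-2-en-1-yl prop-2-enoate
Conditions: 13, iPr2NEt, DMAP (cat.), CH2Cl2, −40 → 0 °C
Reagents that add atoms: none
Why: O-Acylation of the only free hydroxyl, a secondary allylic alcohol, with an acid chloride under amine and DMAP catalysis.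

Step 9
Reactants: 14 (1S)-1-[(5R)-5-[(1R)-1-(tert-butyldimethylsilyloxy)-1-[(4S)-2,2-dimethyl-1,3-dioxolan-4-yl]ethyl]-2-methyl-3-oxocyclopent-1-en-1-yl]prop-2-en-1-yl prop-2-enoate
Product: 15 (1S)-1-[(3S,5R)-5-[(1R)-1-(tert-butyldimethylsilyloxy)-1-[(4S)-2,2-dimethyl-1,3-dioxolan-4-yl]ethyl]-3-hydroxy-2-methylcyclopent-1-en-1-yl]prop-2-en-1-yl prop-2-enoate
Conditions: NaBH4, CeCl3·7H2O, MeOH, −78 °C
Reagents that add atoms: none
Why: Luche reduction: cerium-activated borohydride reduces the enone carbonyl 1,2 and should leave the acrylate alone at −78 °C, with hydride expected anti to the C1 side chain. The alcohol masks the ketone so that the butenolide C6–H is not doubly vinylogous and no ketone α-proton competes in steps 10–12.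

Step 10
Reactants: 15 (1S)-1-[(3S,5R)-5-[(1R)-1-(tert-butyldimethylsilyloxy)-1-[(4S)-2,2-dimethyl-1,3-dioxolan-4-yl]ethyl]-3-hydroxy-2-methylcyclopent-1-en-1-yl]prop-2-en-1-yl prop-2-enoate
Product: 16 (5S)-5-[(3S,5R)-5-[(1R)-1-(tert-butyldimethylsilyloxy)-1-[(4S)-2,2-dimethyl-1,3-dioxolan-4-yl]ethyl]-3-hydroxy-2-methylcyclopent-1-en-1-yl]furan-2(5H)-one
Conditions: second-generation Grubbs catalyst RuCl2(=CHPh)(PCy3)(H2IMes) (5 mol%), CH2Cl2 (5 mM), 40 °C
Reagents that add atoms: none
Why: Ring-closing metathesis of an allylic acrylate to a butenolide, a standard use of this catalyst. The only other alkene is tetrasubstituted and inert, and the C10 vinyl group is still masked as the dioxolane, so no six-membered carbocycle can form.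

Step 11
Reactants: 16 (5S)-5-[(3S,5R)-5-[(1R)-1-(tert-butyldimethylsilyloxy)-1-[(4S)-2,2-dimethyl-1,3-dioxolan-4-yl]ethyl]-3-hydroxy-2-methylcyclopent-1-en-1-yl]furan-2(5H)-one; 8 vinylmagnesium bromide
Product: 17 (4R,5S)-5-[(3S,5R)-5-[(1R)-1-(tert-butyldimethylsilyloxy)-1-[(4S)-2,2-dimethyl-1,3-dioxolan-4-yl]ethyl]-3-hydroxy-2-methylcyclopent-1-en-1-yl]-4-ethenyloxolan-2-one
Conditions: 8 (5 equiv), CuBr·SMe2 (2 equiv), THF/Me2S, −78 → −40 °C; aq. NH4Cl
Reagents that add atoms: none
Why: Copper-mediated conjugate addition of a vinyl Grignard reagent to a γ-substituted butenolide; the nucleophile should enter anti to the cyclopentenyl group on C6 and set C7 trans. The free hydroxyl only consumes one equivalent of reagent.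

Step 12
Reactants: 17 (4R,5S)-5-[(3S,5R)-5-[(1R)-1-(tert-butyldimethylsilyloxy)-1-[(4S)-2,2-dimethyl-1,3-dioxolan-4-yl]ethyl]-3-hydroxy-2-methylcyclopent-1-en-1-yl]-4-ethenyloxolan-2-one
Product: 18 (3S,4S,5S)-5-[(3S,5R)-5-[(1R)-1-(tert-butyldimethylsilyloxy)-1-[(4S)-2,2-dimethyl-1,3-dioxolan-4-yl]ethyl]-3-hydroxy-2-methylcyclopent-1-en-1-yl]-4-ethenyl-3-methyloxolan-2-one
Conditions: LiN(iPr)2 (2.2 equiv), THF, −78 °C; MeI, −78 → −50 °C
Reagents that add atoms: iodomethane, CI
Why: Alkylation of the lactone lithium enolate (the C3 alkoxide is inert to iodomethane at this temperature) should occur anti to the neighbouring C7 vinyl group and give the all-trans lactone with C11 as in the target.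

Step 13
Reactants: 18 (3S,4S,5S)-5-[(3S,5R)-5-[(1R)-1-(tert-butyldimethylsilyloxy)-1-[(4S)-2,2-dimethyl-1,3-dioxolan-4-yl]ethyl]-3-hydroxy-2-methylcyclopent-1-en-1-yl]-4-ethenyl-3-methyloxolan-2-one
Product: 19 (3S,4S,5S)-5-[(5R)-5-[(1R)-1-(tert-butyldimethylsilyloxy)-1-[(4S)-2,2-dimethyl-1,3-dioxolan-4-yl]ethyl]-2-methyl-3-oxocyclopent-1-en-1-yl]-4-ethenyl-3-methyloxolan-2-one
Conditions: Dess–Martin periodinane, NaHCO3, CH2Cl2, 0 °C → rt
Reagents that add atoms: none
Why: Dess–Martin oxidation of the secondary allylic alcohol restores the cyclopentenone needed for enolate formation; with the lactone now saturated, the C6 hydrogen is no longer unusually acidic.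

Step 14
Reactants: 19 (3S,4S,5S)-5-[(5R)-5-[(1R)-1-(tert-butyldimethylsilyloxy)-1-[(4S)-2,2-dimethyl-1,3-dioxolan-4-yl]ethyl]-2-methyl-3-oxocyclopent-1-en-1-yl]-4-ethenyl-3-methyloxolan-2-one
Product: 20 (3S,4S,5S)-5-[(5R)-5-[(2R,3S)-2-(tert-butyldimethylsilyloxy)-3,4-dihydroxybutan-2-yl]-2-methyl-3-oxocyclopent-1-en-1-yl]-4-ethenyl-3-methyloxolan-2-one
Conditions: AcOH/H2O (4:1), 40 °C
Reagents that add atoms: none
Why: Mild aqueous acid hydrolyses the terminal isopropylidene acetal; the tertiary silyl ether, the lactone and the enone should tolerate these conditions.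

Step 15
Reactants: 20 (3S,4S,5S)-5-[(5R)-5-[(2R,3S)-2-(tert-butyldimethylsilyloxy)-3,4-dihydroxybutan-2-yl]-2-methyl-3-oxocyclopent-1-en-1-yl]-4-ethenyl-3-methyloxolan-2-one
Product: 21 (3S,4S,5S)-5-[(5R)-5-[(2S)-2-(tert-butyldimethylsilyloxy)but-3-en-2-yl]-2-methyl-3-oxocyclopent-1-en-1-yl]-4-ethenyl-3-methyloxolan-2-one
Conditions: PPh3, imidazole, I2, toluene, 80 °C
Reagents that add atoms: none
Why: Garegg–Samuelsson olefination of a terminal 1,2-diol: the primary hydroxyl becomes the iodide, the secondary one an oxyphosphonium group, and iodide-induced reductive elimination gives the vinyl group without substitution at the hindered carbon. C10 is not touched, and the dioxolane-derived centre disappears.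

Step 16
Reactants: 21 (3S,4S,5S)-5-[(5R)-5-[(2S)-2-(tert-butyldimethylsilyloxy)but-3-en-2-yl]-2-methyl-3-oxocyclopent-1-en-1-yl]-4-ethenyl-3-methyloxolan-2-one (two molecules)
Product: 22 (1S,1′S,5R,5′R)-5,5′-bis[(2S)-2-(tert-butyldimethylsilyloxy)but-3-en-2-yl]-4,4′-bis[(2S,3S,4S)-3-ethenyl-4-methyl-5-oxooxolan-2-yl]-3,3′-dimethyl-[1,1′-bi(cyclopentane)]-3,3′-diene-2,2′-dione
Conditions: LiN(iPr)2 (1.05 equiv), THF, −78 °C; then CuCl2 in DMF, −78 → −40 °C
Reagents that add atoms: none
Why: Oxidative homocoupling of a lithium enolate with CuCl2 (divalent copper as one-electron oxidant). Kinetic deprotonation should take place at the α′-methylene C2 rather than at the hindered tertiary lactone α-hydrogen, and oxidation gives an α-keto radical localised on C2. Each half should form the C2–C2′ bond on the face opposite the bulky C1 side chain, which gives the C2-symmetric trans,trans dimer.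

Step 17
Reactants: 22 (1S,1′S,5R,5′R)-5,5′-bis[(2S)-2-(tert-butyldimethylsilyloxy)but-3-en-2-yl]-4,4′-bis[(2S,3S,4S)-3-ethenyl-4-methyl-5-oxooxolan-2-yl]-3,3′-dimethyl-[1,1′-bi(cyclopentane)]-3,3′-diene-2,2′-dione
Product: 23 (1S,1′S,5R,5′R)-4,4′-bis[(2S,3S,4S)-3-ethenyl-4-methyl-5-oxooxolan-2-yl]-5,5′-bis[(2S)-2-hydroxybut-3-en-2-yl]-3,3′-dimethyl-[1,1′-bi(cyclopentane)]-3,3′-diene-2,2′-dione
Conditions: HF·pyridine, pyridine/THF, 0 → 35 °C
Reagents that add atoms: none
Why: Fluoride cleavage of the two tertiary silyl ethers under buffered acidic conditions; no free alkoxide is formed, so vinylogous retro-aldol loss of the C10 side chain is avoided.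

Step 18
Reactants: 23 (1S,1′S,5R,5′R)-4,4′-bis[(2S,3S,4S)-3-ethenyl-4-methyl-5-oxooxolan-2-yl]-5,5′-bis[(2S)-2-hydroxybut-3-en-2-yl]-3,3′-dimethyl-[1,1′-bi(cyclopentane)]-3,3′-diene-2,2′-dione
Product: 24 C2–C2′-linked dimer of (1R,2S,6S,7S,10S,11S)-10-hydroxy-3-oxoguaia-4,8-dien-12,6-olide (1α-H, 6β-H, 7α-H, 10β-OH, 11α-CH3 in each half)
Conditions: second-generation Grubbs catalyst RuCl2(=CHPh)(PCy3)(H2IMes) (2 × 5 mol%), CH2Cl2 (1 mM), 40 °C, argon purge
Reagents that add atoms: none
Why: This is ring-closing olefin metathesis of the known type that gives cycloheptenes bearing an allylic tertiary alcohol. The ruthenium benzylidene should exchange first with the less hindered C7 (C7′) vinyl group; the resulting alkylidene then undergoes intramolecular [2+2] cycloaddition with the C10 (C10′) vinyl group and cycloreversion, which forms C8=C9 (C8′=C9′) and releases ethene. Each seven-membered carbocycle is thus closed by joining two monosubstituted alkenes whose anchors C6 and C10 sit on the neighbouring ring atoms C5 and C1, and the ring size enforces the cis alkene. No stereocentre is created; the six centres of each half are already in place and lie outside the reacting carbons. The step needs only chemoselectivity. The tetrasubstituted C4=C5 enone alkenes are too hindered and electron-poor to enter the catalytic cycle. Closure of a seven-membered ring within one half should outrun the eight-, ten- and twelve-membered closures between the halves and, at high dilution, oligomerisation. The trans-substituted lactone and the C1 configuration hold the two vinyl groups of a half close together, and the free C10 hydroxyl, allylic to the hindered vinyl group, is expected to assist reaction at that alkene.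

Step 19
Reactants: 24 C2–C2′-linked dimer of (1R,2S,6S,7S,10S,11S)-10-hydroxy-3-oxoguaia-4,8-dien-12,6-olide
Product: 25 C2–C2′-linked dimer of (1R,2S,6S,7S,10S,11S)-10-hydroxy-3-oxoguai-4-en-12,6-olide
Conditions: H2 (1 atm), RhCl(PPh3)3, benzene/EtOH, rt
Reagents that add atoms: none
Why: Homogeneous hydrogenation with RhCl(PPh3)3 reduces the two cis-disubstituted ring alkenes and should not touch the tetrasubstituted enone double bonds or the lactones; no stereocentre is formed.

Step 20
Reactants: 25 C2–C2′-linked dimer of (1R,2S,6S,7S,10S,11S)-10-hydroxy-3-oxoguai-4-en-12,6-olide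
Product: 26 C2–C2′-linked dimer of (1R,2R,3R,6S,7S,10S,11S)-3α,10β-dihydroxyguai-4-en-12,6-olide
Conditions: NaBH4, CeCl3·7H2O, MeOH/CH2Cl2, −78 °C
Reagents that add atoms: none
Why: Luche 1,2-reduction of both enones; hydride should attack each carbonyl anti to the adjacent C2 substituent (the other half) and give the 3α,3′α-diol, with the hydroxyls cis to the C2–C2′ bond.

Step 21
Reactants: 26 C2–C2′-linked dimer of (1R,2R,3R,6S,7S,10S,11S)-3α,10β-dihydroxyguai-4-en-12,6-olide
Product: 27 C2–C2′-linked dimer of (1R,2R,3S,6S,7S,10S,11S)-10β-hydroxy-3β-(4-nitrobenzoyloxy)guai-4-en-12,6-olide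
Conditions: 4-nitrobenzoic acid, PPh3, DIAD, THF, 0 °C → rt
Reagents that add atoms: 4-nitrobenzoic acid, OC(=O)c1ccc(cc1)[N+](=O)[O-]
Why: Mitsunobu reaction with 4-nitrobenzoic acid, the variant suited to hindered secondary alcohols, inverts both allylic carbinols by SN2 displacement of the oxyphosphonium groups; the tertiary C10 hydroxyls do not react.

Step 22
Reactants: 27 C2–C2′-linked dimer of (1R,2R,3S,6S,7S,10S,11S)-10β-hydroxy-3β-(4-nitrobenzoyloxy)guai-4-en-12,6-olide
Product: 28 C2–C2′-linked dimer of (1R,2R,3S,6S,7S,10S,11S)-3β,10β-dihydroxyguai-4-en-12,6-olide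
Conditions: K2CO3 (cat.), MeOH, 0 °C
Reagents that add atoms: none
Why: Carbonate-catalysed methanolysis cleaves the electron-poor aryl esters by acyl–oxygen fission with retention at C3 and C3′; the trans-fused lactones, whose C11 configuration is the thermodynamically preferred one, should survive.

Step 23
Reactants: 28 C2–C2′-linked dimer of (1R,2R,3S,6S,7S,10S,11S)-3β,10β-dihydroxyguai-4-en-12,6-olide
Product: 29 anabsin
Conditions: camphorsulfonic acid (20 mol%), CH2Cl2 (2 mM), 0 °C → rt
Reagents that add atoms: none
Why: Acid ionises one of the two equivalent allylic alcohols to an allyl cation over C3–C5. The C4′=C5′ alkene of the other half, held over C3 by the C2–C2′ bond, attacks through C5′ (five-membered closure that completes the norbornane, new bond on the α-face of both rings as the tether demands), and the tertiary C4′ cation is captured by the C10′ hydroxyl on the β-face (oxolane closure). This is an allyl-cation–alkene cyclisation terminated by a hydroxyl group; C–O captures of the allyl cation are reversible under the conditions, the C–C bond formation is not.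

## Compound list

1 | 2-methylcyclopentane-1,3-dione | CC1C(=O)CCC1=O | starting material
2 | 2-methyl-3-(2-methylpropoxy)cyclopent-2-en-1-one | CC1=C(OCC(C)C)CCC1=O | intermediate
3 | methyl (4S)-2,2-dimethyl-1,3-dioxolane-4-carboxylate | COC(=O)[C@@H]1COC(C)(C)O1 | starting material
4 | (4S)-N-methoxy-N,2,2-trimethyl-1,3-dioxolane-4-carboxamide (Weinreb amide, not isolated) | CON(C)C(=O)[C@@H]1COC(C)(C)O1 | intermediate
5 | 1-[(4S)-2,2-dimethyl-1,3-dioxolan-4-yl]ethan-1-one | CC(=O)[C@@H]1COC(C)(C)O1 | intermediate
6 | (5S)-5-[(1R)-1-[(4S)-2,2-dimethyl-1,3-dioxolan-4-yl]-1-hydroxyethyl]-2-methyl-3-(2-methylpropoxy)cyclopent-2-en-1-one | CC1=C(OCC(C)C)C[C@@H]([C@@](C)(O)[C@@H]2COC(C)(C)O2)C1=O | intermediate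
7 | (5S)-5-[(1R)-1-(tert-butyldimethylsilyloxy)-1-[(4S)-2,2-dimethyl-1,3-dioxolan-4-yl]ethyl]-2-methyl-3-(2-methylpropoxy)cyclopent-2-en-1-one | CC1=C(OCC(C)C)C[C@@H]([C@@](C)(O[Si](C)(C)C(C)(C)C)[C@@H]2COC(C)(C)O2)C1=O | intermediate
8 | vinylmagnesium bromide | C=C[Mg]Br | starting material
9 | (5R)-5-[(1R)-1-(tert-butyldimethylsilyloxy)-1-[(4S)-2,2-dimethyl-1,3-dioxolan-4-yl]ethyl]-1-ethenyl-2-methyl-3-(2-methylpropoxy)cyclopent-2-en-1-ol (new carbinol centre not assigned; not isolated) | CC1=C(OCC(C)C)C[C@@H]([C@@](C)(O[Si](C)(C)C(C)(C)C)[C@@H]2COC(C)(C)O2)C1(O)C=C | intermediate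
10 | (4R)-4-[(1R)-1-(tert-butyldimethylsilyloxy)-1-[(4S)-2,2-dimethyl-1,3-dioxolan-4-yl]ethyl]-3-ethenyl-2-methylcyclopent-2-en-1-one | CC1=C(C=C)[C@H]([C@@](C)(O[Si](C)(C)C(C)(C)C)[C@@H]2COC(C)(C)O2)CC1=O | intermediate
11 | (5R)-5-[(1R)-1-(tert-butyldimethylsilyloxy)-1-[(4S)-2,2-dimethyl-1,3-dioxolan-4-yl]ethyl]-2-methyl-3-oxocyclopent-1-ene-1-carbaldehyde | CC1=C(C=O)[C@H]([C@@](C)(O[Si](C)(C)C(C)(C)C)[C@@H]2COC(C)(C)O2)CC1=O | intermediate
12 | (4R)-4-[(1R)-1-(tert-butyldimethylsilyloxy)-1-[(4S)-2,2-dimethyl-1,3-dioxolan-4-yl]ethyl]-3-[(1S)-1-hydroxyprop-2-en-1-yl]-2-methylcyclopent-2-en-1-one | CC1=C([C@@H](O)C=C)[C@H]([C@@](C)(O[Si](C)(C)C(C)(C)C)[C@@H]2COC(C)(C)O2)CC1=O | intermediate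
13 | acryloyl chloride (prop-2-enoyl chloride) | C=CC(=O)Cl | starting material
14 | (1S)-1-[(5R)-5-[(1R)-1-(tert-butyldimethylsilyloxy)-1-[(4S)-2,2-dimethyl-1,3-dioxolan-4-yl]ethyl]-2-methyl-3-oxocyclopent-1-en-1-yl]prop-2-en-1-yl prop-2-enoate | CC1=C([C@@H](OC(=O)C=C)C=C)[C@H]([C@@](C)(O[Si](C)(C)C(C)(C)C)[C@@H]2COC(C)(C)O2)CC1=O | intermediate
15 | (1S)-1-[(3S,5R)-5-[(1R)-1-(tert-butyldimethylsilyloxy)-1-[(4S)-2,2-dimethyl-1,3-dioxolan-4-yl]ethyl]-3-hydroxy-2-methylcyclopent-1-en-1-yl]prop-2-en-1-yl prop-2-enoate | CC1=C([C@@H](OC(=O)C=C)C=C)[C@H]([C@@](C)(O[Si](C)(C)C(C)(C)C)[C@@H]2COC(C)(C)O2)C[C@@H]1O | intermediate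
16 | (5S)-5-[(3S,5R)-5-[(1R)-1-(tert-butyldimethylsilyloxy)-1-[(4S)-2,2-dimethyl-1,3-dioxolan-4-yl]ethyl]-3-hydroxy-2-methylcyclopent-1-en-1-yl]furan-2(5H)-one | CC1=C([C@H]2OC(=O)C=C2)[C@H]([C@@](C)(O[Si](C)(C)C(C)(C)C)[C@@H]2COC(C)(C)O2)C[C@@H]1O | intermediate
17 | (4R,5S)-5-[(3S,5R)-5-[(1R)-1-(tert-butyldimethylsilyloxy)-1-[(4S)-2,2-dimethyl-1,3-dioxolan-4-yl]ethyl]-3-hydroxy-2-methylcyclopent-1-en-1-yl]-4-ethenyloxolan-2-one | CC1=C([C@H]2OC(=O)C[C@@H]2C=C)[C@H]([C@@](C)(O[Si](C)(C)C(C)(C)C)[C@@H]2COC(C)(C)O2)C[C@@H]1O | intermediate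
18 | (3S,4S,5S)-5-[(3S,5R)-5-[(1R)-1-(tert-butyldimethylsilyloxy)-1-[(4S)-2,2-dimethyl-1,3-dioxolan-4-yl]ethyl]-3-hydroxy-2-methylcyclopent-1-en-1-yl]-4-ethenyl-3-methyloxolan-2-one | CC1=C([C@H]2OC(=O)[C@@H](C)[C@@H]2C=C)[C@H]([C@@](C)(O[Si](C)(C)C(C)(C)C)[C@@H]2COC(C)(C)O2)C[C@@H]1O | intermediate
19 | (3S,4S,5S)-5-[(5R)-5-[(1R)-1-(tert-butyldimethylsilyloxy)-1-[(4S)-2,2-dimethyl-1,3-dioxolan-4-yl]ethyl]-2-methyl-3-oxocyclopent-1-en-1-yl]-4-ethenyl-3-methyloxolan-2-one | CC1=C([C@H]2OC(=O)[C@@H](C)[C@@H]2C=C)[C@H]([C@@](C)(O[Si](C)(C)C(C)(C)C)[C@@H]2COC(C)(C)O2)CC1=O | intermediate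
20 | (3S,4S,5S)-5-[(5R)-5-[(2R,3S)-2-(tert-butyldimethylsilyloxy)-3,4-dihydroxybutan-2-yl]-2-methyl-3-oxocyclopent-1-en-1-yl]-4-ethenyl-3-methyloxolan-2-one | CC1=C([C@H]2OC(=O)[C@@H](C)[C@@H]2C=C)[C@H]([C@@](C)(O[Si](C)(C)C(C)(C)C)[C@@H](O)CO)CC1=O | intermediate
21 | (3S,4S,5S)-5-[(5R)-5-[(2S)-2-(tert-butyldimethylsilyloxy)but-3-en-2-yl]-2-methyl-3-oxocyclopent-1-en-1-yl]-4-ethenyl-3-methyloxolan-2-one | CC1=C([C@H]2OC(=O)[C@@H](C)[C@@H]2C=C)[C@H]([C@@](C)(O[Si](C)(C)C(C)(C)C)C=C)CC1=O | intermediate
22 | (1S,1′S,5R,5′R)-5,5′-bis[(2S)-2-(tert-butyldimethylsilyloxy)but-3-en-2-yl]-4,4′-bis[(2S,3S,4S)-3-ethenyl-4-methyl-5-oxooxolan-2-yl]-3,3′-dimethyl-[1,1′-bi(cyclopentane)]-3,3′-diene-2,2′-dione | CC1=C([C@H]2OC(=O)[C@@H](C)[C@@H]2C=C)[C@H]([C@@](C)(O[Si](C)(C)C(C)(C)C)C=C)[C@H](C1=O)[C@H]1C(=O)C(C)=C([C@H]2OC(=O)[C@@H](C)[C@@H]2C=C)[C@@H]1[C@@](C)(O[Si](C)(C)C(C)(C)C)C=C | intermediate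
23 | (1S,1′S,5R,5′R)-4,4′-bis[(2S,3S,4S)-3-ethenyl-4-methyl-5-oxooxolan-2-yl]-5,5′-bis[(2S)-2-hydroxybut-3-en-2-yl]-3,3′-dimethyl-[1,1′-bi(cyclopentane)]-3,3′-diene-2,2′-dione (tetraene, key-step precursor) | CC1=C([C@H]2OC(=O)[C@@H](C)[C@@H]2C=C)[C@H]([C@@](C)(O)C=C)[C@H](C1=O)[C@H]1C(=O)C(C)=C([C@H]2OC(=O)[C@@H](C)[C@@H]2C=C)[C@@H]1[C@@](C)(O)C=C | intermediate
24 | C2–C2′-linked dimer of (1R,2S,6S,7S,10S,11S)-10-hydroxy-3-oxoguaia-4,8-dien-12,6-olide (key-step product) | CC1=C2[C@H]3OC(=O)[C@@H](C)[C@@H]3C=C[C@](C)(O)[C@@H]2[C@H](C1=O)[C@H]1C(=O)C(C)=C2[C@H]3OC(=O)[C@@H](C)[C@@H]3C=C[C@](C)(O)[C@H]12 | intermediate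
25 | C2–C2′-linked dimer of (1R,2S,6S,7S,10S,11S)-10-hydroxy-3-oxoguai-4-en-12,6-olide | CC1=C2[C@H]3OC(=O)[C@@H](C)[C@@H]3CC[C@](C)(O)[C@@H]2[C@H](C1=O)[C@H]1C(=O)C(C)=C2[C@H]3OC(=O)[C@@H](C)[C@@H]3CC[C@](C)(O)[C@H]12 | intermediate
26 | C2–C2′-linked dimer of (1R,2R,3R,6S,7S,10S,11S)-3α,10β-dihydroxyguai-4-en-12,6-olide | CC1=C2[C@H]3OC(=O)[C@@H](C)[C@@H]3CC[C@](C)(O)[C@@H]2[C@H]([C@H]1O)[C@H]1[C@@H](O)C(C)=C2[C@H]3OC(=O)[C@@H](C)[C@@H]3CC[C@](C)(O)[C@H]12 | intermediate
27 | C2–C2′-linked dimer of (1R,2R,3S,6S,7S,10S,11S)-10β-hydroxy-3β-(4-nitrobenzoyloxy)guai-4-en-12,6-olide | CC1=C2[C@H]3OC(=O)[C@@H](C)[C@@H]3CC[C@](C)(O)[C@@H]2[C@H]([C@@H]1OC(=O)c4ccc(cc4)[N+](=O)[O-])[C@H]1[C@H](OC(=O)c4ccc(cc4)[N+](=O)[O-])C(C)=C2[C@H]3OC(=O)[C@@H](C)[C@@H]3CC[C@](C)(O)[C@H]12 | intermediate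
28 | C2–C2′-linked dimer of (1R,2R,3S,6S,7S,10S,11S)-3β,10β-dihydroxyguai-4-en-12,6-olide | CC1=C2[C@H]3OC(=O)[C@@H](C)[C@@H]3CC[C@](C)(O)[C@@H]2[C@H]([C@@H]1O)[C@H]1[C@H](O)C(C)=C2[C@H]3OC(=O)[C@@H](C)[C@@H]3CC[C@](C)(O)[C@H]12 | intermediate
29 | anabsin | CC1=C2[C@H]3OC(=O)[C@@H](C)[C@@H]3CC[C@](C)(O)[C@@H]2[C@H]2[C@@H]3[C@@H]4[C@]5([C@H]6OC(=O)[C@@H](C)[C@@H]6CC[C@]4(C)O[C@@]5(C)[C@H]3O)[C@@H]12 | target

## Step count and least certain steps

Total: 23 steps. Longest linear sequence: 22 steps (steps 1 and 3–23, from 1 to 29); step 2 is a one-step side branch.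

**Step 18 (key step).** Metathesis between the two halves or between molecules may compete with the two seven-membered closures. Engagement of the C10 vinyl group next to a quaternary carbon may also be slow enough for the catalyst to decay and isomerise alkenes. Fallback: close the ring before the halves are joined. Starting from 21, ring-closing metathesis with the same catalyst in toluene at 80 °C would give the tricyclic silyl ether F1. Enolate coupling of F1 under the conditions of step 16 would give the bis(silyl ether) F2, and HF·pyridine would return to the route at 24.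

**Step 3.** Lithium may chelate the ketone and a dioxolane oxygen, which would reverse the facial preference at C10 and change the chair in which C1 is set. Proton transfer from ketone 5 to the enolate and retro-aldol cleavage on warming are also possible. Fallback: starting from 2, LiN(iPr)2 and Me3SiCl give the silyl dienol ether F3. Its Mukaiyama aldol reaction with 5 under BF3·OEt2, a monodentate Lewis acid that cannot chelate and enforces an open, Felkin-controlled transition state, would return to the route at 6.

**Step 7.** A facial bias from the C1 side chain may oppose the catalyst, and uncatalysed addition promoted by residual magnesium salts would erode selectivity at C6. Fallback: starting from 11, plain addition of 8 at −78 °C would give 12 together with its C6 epimer F4. After separation 12 continues through step 8, and F4 is converted into the same acrylate by Mitsunobu esterification with acrylic acid (inversion at C6), so both epimers return to the route at 14.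

**Step 16.** Coupling of two hindered α-keto radicals may be slow compared with chlorine transfer from the oxidant or proton transfer between enolate and product, and attack syn to the C1 side chain would give cis-configured isomers. Fallback: starting from 21, two equivalents of the lithium enolate are joined with iPr2SiCl2 to give the silicon-tethered bis(dienol ether) F5. Intramolecular oxidative coupling with (NH4)2Ce(NO3)6 and NaHCO3 in MeCN at −30 °C, followed by loss of the silicon tether on work-up, would return to the route at 22.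

**Step 21.** Elimination to a cyclopentadiene or SN2′ substitution may compete with SN2 inversion at these hindered allylic carbinols, and the double reaction may stop halfway. Fallback: starting from 25, reagent-controlled Corey–Bakshi–Shibata reduction with catecholborane, using the oxazaborolidine enantiomer that delivers hydride to the α-face of both equivalent ketones, would lead directly back to the route at 28 and make steps 20–22 unnecessary.

**Step 23.** The allyl cation may lose a proton to give a cyclopentadiene, be trapped by the C10 hydroxyl of its own half, or the tertiary C10 carbinols may dehydrate before the alkene of the other half attacks. Fallback: starting from 27, BF3·OEt2 in CH2Cl2 at −78 °C ionises one allylic 4-nitrobenzoate while the second C3 oxygen stays acylated. The same cyclisation would give 3′-O-(4-nitrobenzoyl)anabsin F6, and methanolysis with K2CO3 would return to the route at 29.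

## Further compounds

F1 | step 18 | (1R,6S,7S,10S,11S)-10-(tert-butyldimethylsilyloxy)-3-oxoguaia-4,8-dien-12,6-olide | CC1=C2[C@H]3OC(=O)[C@@H](C)[C@@H]3C=C[C@](C)(O[Si](C)(C)C(C)(C)C)[C@@H]2CC1=O
F2 | step 18 | bis(tert-butyldimethylsilyl) ether of 24 | CC1=C2[C@H]3OC(=O)[C@@H](C)[C@@H]3C=C[C@](C)(O[Si](C)(C)C(C)(C)C)[C@@H]2[C@H](C1=O)[C@H]1C(=O)C(C)=C2[C@H]3OC(=O)[C@@H](C)[C@@H]3C=C[C@](C)(O[Si](C)(C)C(C)(C)C)[C@H]12
F3 | step 3 | 2-methyl-1-(2-methylpropoxy)-3-(trimethylsilyloxy)cyclopenta-1,3-diene | CC1=C(OCC(C)C)CC=C1O[Si](C)(C)C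
F4 | step 7 | (4R)-4-[(1R)-1-(tert-butyldimethylsilyloxy)-1-[(4S)-2,2-dimethyl-1,3-dioxolan-4-yl]ethyl]-3-[(1R)-1-hydroxyprop-2-en-1-yl]-2-methylcyclopent-2-en-1-one | CC1=C([C@H](O)C=C)[C@H]([C@@](C)(O[Si](C)(C)C(C)(C)C)[C@@H]2COC(C)(C)O2)CC1=O
F5 | step 16 | diisopropylsilylene bis(dienol ether) of 21 | CC1=C([C@H]2OC(=O)[C@@H](C)[C@@H]2C=C)[C@H]([C@@](C)(O[Si](C)(C)C(C)(C)C)C=C)C=C1O[Si](C(C)C)(C(C)C)OC1=C[C@@H]([C@@](C)(O[Si](C)(C)C(C)(C)C)C=C)C([C@H]2OC(=O)[C@@H](C)[C@@H]2C=C)=C1C
F0 | step 21 | none | none
F6 | step 23 | 3′-O-(4-nitrobenzoyl)anabsin | CC1=C2[C@H]3OC(=O)[C@@H](C)[C@@H]3CC[C@](C)(O)[C@@H]2[C@H]2[C@@H]3[C@@H]4[C@]5([C@H]6OC(=O)[C@@H](C)[C@@H]6CC[C@]4(C)O[C@@]5(C)[C@H]3OC(=O)c7ccc(cc7)[N+](=O)[O-])[C@@H]12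
A1 | alternative 1 | anabsin 3′-O-tert-butyldimethylsilyl ether | CC1=C2[C@H]3OC(=O)[C@@H](C)[C@@H]3CC[C@](C)(O)[C@@H]2[C@H]2[C@@H]3[C@@H]4[C@]5([C@H]6OC(=O)[C@@H](C)[C@@H]6CC[C@]4(C)O[C@@]5(C)[C@H]3O[Si](C)(C)C(C)(C)C)[C@@H]12
A2 | alternative 2 | 11(13),11′(13′)-bis(methylene) C2–C2′ bis-enone bis(trimethylsilyl) ether | CC1=C2[C@H]3OC(=O)C(=C)[C@@H]3CC[C@](C)(O[Si](C)(C)C)[C@@H]2[C@H](C1=O)[C@H]1C(=O)C(C)=C2[C@H]3OC(=O)C(=C)[C@@H]3CC[C@](C)(O[Si](C)(C)C)[C@H]12
A3 | alternative 3 | norbornane hydroxy ketone (C3 carbinol, C3′ ketone) | CC1=C2[C@H]3OC(=O)[C@@H](C)[C@@H]3CC[C@](C)(O)[C@@H]2[C@H]2[C@@H]3[C@@H]4[C@@]([C@H]5OC(=O)[C@@H](C)[C@@H]5CC[C@]4(C)O)([C@H](C)C3=O)[C@@]12O
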